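Hold the time at 12 min and compare every run there, and watch how much reagent has gone into products by then.

| setting | alder | oak | birch | flask |
|---|---|---|---|---|
| substrate | 0.56 M | 0.88 M | 0.40 M | 0.40 M |
| reagent | 0.80 M | 0.80 M | 1.2 M | 0.800 M |
| remark | run made earlier | run made earlier | run made earlier |  |
| time |  |  |  | 12 min |

| run | time / min | substrate / % | first product / % | double product / % |
|---|---|---|---|---|
| alder | 0.833 | 38.8 | 52.0 | 7.1 |
| alder | 2.00 | 26.4 | 56.5 | 12.3 |
| alder | 4.00 | 19.8 | 53.4 | 15.9 |
| alder | 6.00 | 14.9 | 48.6 | 19.3 |
| alder | 8.00 | 13.2 | 45.1 | 21.6 |
| alder | 12.0 | 9.7 | 36.0 | 25.0 |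
| alder | 15.0 | 7.6 | 31.0 | 27.4 |
| oak | 1.00 | 45.0 | 48.0 | 4.9 |
| oak | 2.00 | 39.2 | 49.6 | 8.1 |
| oak | 2.50 | 37.2 | 48.5 | 7.7 |
| oak | 4.00 | 34.2 | 46.6 | 8.3 |
| oak | 6.00 | 31.0 | 44.6 | 10.0 |
| oak | 10.0 | 27.5 | 38.1 | 11.1 |
| oak | 15.0 | 25.0 | 30.3 | 11.7 |
| birch | 1.33 | 11.4 | 60.6 | 24.0 |
| birch | 4.00 | 3.2 | 44.5 | 42.0 |
| birch | 6.00 | 1.9 | 33.3 | 49.7 |
| birch | 10.0 | 0.1 | 19.8 | 58.9 |
| birch | 15.0 | 0.8 | 11.2 | 64.7 |

(standard deviation of a reading: 0.5 percentage points)

- amounts and yields of by-product count crystals too
- given per volume of solution although it is solid: crystals
- what was read earlier has a scatter of 0.5 percentage points, one standard deviation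
- on the list of suspects stand: substrate + reagent -> first product + by-product; reagent + first product -> double product + by-product; first product + by-product -> side product; crystals <-> by-product; reagent <-> dormant form

1. how much substrate there is at 12 min, in percent of the substrate charged
2. how much first product there is at 12 min, in percent of the substrate charged
3. how much double product there is at 12 min, in percent of the substrate charged

By the list of suspects, each substrate gone has taken one reagent and each double product one more, while the step to side product takes none. So reagent built into products per substrate charged is one plus the surplus: double product minus substrate left, both as fractions of the charge. Reagent standing as dormant form is not in this count. Zero on this scale is the symmetric case, one reagent built in per substrate. Alder, charged at 1.43 equivalents of reagent, reads 15.3% at 12.0 min. Birch, at 3.00, has no reading there, but between its last two it reads about 60.8%. The flask, at 2.00, lies 0.454 of the way from alder to birch on the logarithm of that ratio. Estimate the flask's surplus, double product minus substrate left, at 36.0%.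

Put substrate on the same line, from 9.7% in alder to about 0.450% in birch. That gives 5.51%, hence double product 41.5%. This link is weak: the two ends differ by a factor of 21.6, and a straight line across such a span is a poor guide. Interpolate its logarithm instead. Commit to substrate 2.41% and double product 38.4%. The surplus says nothing of how first product and side product share the rest.

The forecast, which “interpolated between alder and birch by excess reagent at 4 min” where my line runs at 12 min, stands at 3.8% substrate, 30% first product and 39% double product.

The flask gives 2.96% substrate, 30.8% first product and 37.1% double product.

    substrate + reagent → first product + by-product (k = 0.0458 M⁻¹ s⁻¹)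
    reagent + first product → double product + by-product (k = 0.0109 M⁻¹ s⁻¹)
    first product + by-product → side product (k = 0.00494 M⁻¹ s⁻¹)
    crystals ⇌ by-product, rate k4*(cs4 - [by-product]) while solid is left; crystals form when [by-product] > cs4 (solubility = 0.180 M, k = 0.592 s⁻¹)
    reagent ⇌ dormant form (K = 3.00, k = 0.0112 s⁻¹)

At 12.0 min the flask holds reagent at 7.42% of its charge beside 0.204 M of dormant form. Add the flask's substrate to the surplus 36.0%: double product comes to 39.0%, against 37.1%.

Now take a neighbour flask with 0.68 M of substrate and the same reagent, between oak and alder on the ratio. Oak reads about −15.2% between its readings, so the estimated surplus comes to 2.22%, close to zero. The neighbour flask gives 18.1% double product and 15.2% substrate, a surplus of 2.90%.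

(The earlier runs and the new flask stem from a simulated flask for an exercise.)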